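(All runs come from a simulation for substances that don't exist; scatter was added.)

Total complex, in whatever form, stays at 0.032 M through a run, and zeta, theta, green, grey and violet were charged alike. The flasks differ in one concentration, [incoming ligand], and your hunch is that the level of complex with two exchanged follows that charge.

all flasks: starting complex 0.032 M
- zeta: incoming ligand 0.033 M; run made earlier
- theta: incoming ligand 0.12 M; run made earlier
- green: incoming ligand 0.0256 M; time 2.5 min
- grey: incoming ligand 0.0320 M; time 2.5 min
- violet: incoming ligand 0.0960 M; time 2.5 min

| run | time / min | complex with two exchanged / % | complex with one exchanged / % |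
|---|---|---|---|
| zeta | 0.167 | 4.4 | 10.9 |
| zeta | 0.417 | 5.0 | 10.6 |
| zeta | 0.667 | 6.2 | 11.3 |
| zeta | 1.00 | 6.9 | 12.6 |
| zeta | 1.50 | 6.7 | 10.6 |
| zeta | 2.00 | 5.8 | 11.7 |
| zeta | 2.50 | 6.5 | 9.4 |
| theta | 0.200 | 14.2 | 9.9 |
| theta | 0.333 | 19.5 | 9.7 |
| theta | 0.500 | 22.9 | 11.3 |
| theta | 0.667 | 22.3 | 9.8 |
| theta | 1.00 | 23.1 | 8.4 |
| theta | 1.50 | 23.3 | 10.2 |
| theta | 2.50 | 22.6 | 10.1 |

(standard deviation of a reading: 1 percentage point)

- complex with two exchanged at the end, in percent of the starting complex charged, for each flask in turn (green, grey, violet)



1. Zeta's complex with two exchanged stays roughly flat from 1.00 min and averages 6.47%. Theta's stays flat from 1.00 min and averages 23.0%. The asked time 2.5 min is later than both, so these plateau readings can serve as end values.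

2. Your hunch survives. From zeta to theta, [incoming ligand] rises by a factor of 3.64, and the plateau reading by 3.55.

3. That suggests one number to carry: the capture share, meaning the moles of complex with two exchanged at the plateau per mole of incoming ligand charged. Zeta reads 6.28% and theta 6.13%, so the mean is 6.21%.

4. My reckoning takes the end level as the capture share times [incoming ligand] charged, divided by [starting complex] charged. Green gets 4.96%, grey 6.21% and violet 18.6%. Green and grey lie below zeta's charge, so those two lean on the rule outside the charges read.

The forecast gives 4.9%, 6.2% and 18.3%, with violet below mine, on the ground that “about 6% of the charged ligand ends up as two-exchanged complex”.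

The flasks give 4.03%, 5.38% and 19.0%.

    starting complex + incoming ligand ⇌ leaving ligand + complex with one exchanged (K = 6.30, k = 1.30 M⁻¹ s⁻¹)
    complex with one exchanged + incoming ligand ⇌ leaving ligand + complex with two exchanged (K = 35.0, k = 7.20 M⁻¹ s⁻¹)
    complex with two exchanged + incoming ligand ⇌ leaving ligand + complex with three exchanged (K = 2.80, k = 12.0 M⁻¹ s⁻¹)
    incoming ligand → decomposed reagent (k = 0.130 s⁻¹)
    leaving ligand → by-product carried off (k = 0.0980 s⁻¹)

Measured by the capture share, grey comes to 5.38% and violet to 6.33%, against the 6.21% read from the runs. In grey, 68.8% of the charged incoming ligand ends as decomposed reagent, and 0% of this limiting reagent remains. That decomposition is part of what holds the share down: with the step taken away, grey's complex with two exchanged ends at 14.5% instead of 5.38%.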